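The numbers in the tables stem from a simulated flask for an exercise, noise included.

At early times the oak run already keeps a tidy account: product and substrate add up to 101% of the charge at 3.00 min and to 100% at 15.0 min, so I see no side loss and can keep books on the substrate.

the same everywhere: free catalyst 0.20 mM
- oak: substrate 0.030 M; reagent 0.18 M; temperature 95 °C; run made earlier
- elm: substrate 0.054 M; reagent 0.18 M; temperature 106 °C; run made earlier
- larch: substrate 0.11 M; reagent 0.18 M; temperature 95 °C; run made earlier
- cedar: substrate 0.10 M; reagent 0.097 M; temperature 106 °C; run made earlier
- zeta: substrate 0.10 M; reagent 0.180 M; at 110 °C until 3.0 min, from then on at 90 °C; time 15 min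
- delta: substrate 0.025 M; reagent 0.0500 M; at 90 °C throughout; time 15 min

- oak (time / min: product / %, substrate / %): 3.00: 10.2, 91.0; 6.00: 16.8, 82.2; 10.0: 26.6, 72.7; 12.0: 31.3, 69.0; 15.0: 37.0, 63.0
- elm (time / min: product / %, substrate / %): 0.667: 2.9, 98.2; 2.00: 7.8, 92.3; 4.00: 14.1, 85.4; 5.00: 17.8, 82.0; 8.00: 25.6, 74.3
- larch (time / min: product / %, substrate / %): 1.33: 2.7, 97.6; 2.00: 3.8, 97.4; 4.00: 7.7, 93.0; 8.00: 13.1, 86.9; 15.0: 21.9, 78.8
- cedar (time / min: product / %, substrate / %): 0.667: 0.8, 98.1; 2.00: 2.6, 97.0; 4.00: 5.9, 94.7; 5.00: 7.1, 93.5; 8.00: 11.6, 88.7

(standard deviation of a reading: 0.5 percentage points)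

- which of the two ends with the higher amount of product, in percent of the substrate charged ("neither" if they lie within 2 percentage points) (zeta / delta / neither)
- product at the end, in percent of the substrate charged, zeta
- product at the end, in percent of the substrate charged, delta



I take one reagent to go with each substrate. Substrate is then the limiting reagent in zeta, with 0.10 M against 0.180 M of reagent, and in delta, with 0.025 M against 0.0500 M.

The larch reading at 15.0 min comes to 120 turnovers, and this is the quantity I carry: the turnover count, product formed per catalyst charged. Zeta's charge is worth 500 turnovers. Zeta resembles larch closely, with 0.10 M of substrate against 0.11 M and the same reagent. Its 3.0 min at 110 °C and 12.0 min at 90 °C lie on either side of larch's 95 °C, and I let the two stretches cancel. So I enter the larch count for zeta, which books 24.1% as product and leaves 75.9% as substrate, and the account closes.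

Delta's charge is worth 125 turnovers. Its nearest run is oak, with a count of 55.5. I take the count as proportional to reagent and let delta's 0.025 M of substrate stand for oak's 0.030 M, which gives 15.4 turnovers, or 12.3% of delta's substrate. Delta runs cooler than oak, at 90 °C against 95 °C, so I read this figure as somewhat high.

The forecast names zeta as the higher, with zeta at 23% (range 20% to 26%) and delta at 9.5% (range 7% to 12.5%). For delta, its constant “is scaled by reagent” as well, but it starts from a different figure and lands below my uncorrected entry.

The flasks give 22.6% for zeta and 10.2% for delta, so zeta ends higher.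

    2 free catalyst → spent catalyst (k = 76.0 /M/min, Ea = 76.0 kJ/mol)
    substrate + reagent + free catalyst → product + free catalyst, rate k2*[substrate]*[reagent]*[free catalyst]/(1 + ([substrate]/sat2)) (0.0640 M, k = 2400 /M²/min, Ea = 47.0 kJ/mol)
    (constants at 110 °C)

Both values lie inside the forecast's ranges. Zeta's product moves by 5 points when its reagent goes down to 0.139 M, which exceeds the 2.6 percentage points between zeta's result and the forecast's low end. Zeta's own count comes to 113 turnovers, against larch's 120. Zeta's charges held at 90 °C throughout end at 19.2% product, a count of 95.9, lower than larch's 120.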